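## Retrosynthetic overview

- The 14-membered carbocycle is opened last at the (E)-C2=C3 alkene (ring-closing metathesis of vinyl groups on the fully substituted C1 and C4); the C4–C6 β-hydroxy ketone is cut at C5–C6 (C5,O-dimetalated carbinol fragment plus C6 aldehyde, then oxidation).
- Key disconnection: the oxolane (O, C1, C14, C13, C12) is cut at C13–C14 and at O–C12, giving a 1,3-C,O-dianion (C14 carbanion and C1 alkoxide, from a β-hydroxy sulfide) and a 1,2-dielectrophile (C13 triflate and C11–C12 epoxide).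
- Enabling feature: the methyl-bearing oxolane carbon C12 carries the exocyclic acetoxy carbon C11, so the ring is a 2-(1-oxyalkyl)oxolane, the retron of a 5-exo opening of a 2,3-epoxy alcohol derivative; the isopropyl-bearing oxolane carbon C1 is a tertiary carbinol with a CH2 arm (C14).
- Stereocentres: C1, C4 and C11/C12 come from D-tartrate Sharpless epoxides (C12 by inversion in the key step), C8 from (S)-citronellol.
- Ring order: oxolane first (key step), 14-membered carbocycle last.

Key step: step 10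

Remark on the chemistry: atoms are numbered as in cembranes (C1 = oxolane carbon with isopropyl, C12 = oxolane carbon with methyl, C11 = acetoxy carbon, C4 = tertiary carbinol, C6 = ketone, C8 = methyl-bearing methine); (S)-citronellol and (R)-2-methylglycidol are taken as commercial materials of high enantiomeric purity.

## Route

Step 1
Reactants: 1 (S)-citronellol
Product: 2 tert-butyl{[(3S)-3,7-dimethyloct-6-en-1-yl]oxy}diphenylsilane
Conditions: TBDPSCl, imidazole, CH2Cl2, 0 °C → rt
Reagents that add atoms: tert-butyl(chloro)diphenylsilane, CC(C)(C)[Si](Cl)(c1ccccc1)c1ccccc1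
Why: Silyl ether formation on the primary alcohol gives a protecting group that should survive the oxidation, organocopper and mild acid steps; C8 is not touched.

Step 2
Reactants: 2 tert-butyl{[(3S)-3,7-dimethyloct-6-en-1-yl]oxy}diphenylsilane
Product: 3 (2E,6S)-8-{[tert-butyl(diphenyl)silyl]oxy}-2,6-dimethyloct-2-en-1-ol
Conditions: SeO2 (0.3 equiv), t-BuOOH (3 equiv), salicylic acid (0.1 equiv), CH2Cl2, rt
Reagents that add atoms: tert-butyl hydroperoxide, CC(C)(C)OO
Why: Riley allylic oxidation with catalytic SeO2 (ene reaction, then [2,3]-sigmatropic shift) should hydroxylate the (E)-methyl group of the trisubstituted alkene and give the (E)-2-methylallylic alcohol; no stereocentre is formed.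

Step 3
Reactants: 3 (2E,6S)-8-{[tert-butyl(diphenyl)silyl]oxy}-2,6-dimethyloct-2-en-1-ol
Product: 4 [(2R,3R)-3-[(3S)-5-{[tert-butyl(diphenyl)silyl]oxy}-3-methylpentyl]-2-methyloxiran-2-yl]methanol
Conditions: Ti(OiPr)4 (10 mol %), D-(−)-diisopropyl tartrate (12 mol %), t-BuOOH (2 equiv), 4 Å molecular sieves, CH2Cl2, −20 °C
Reagents that add atoms: tert-butyl hydroperoxide, CC(C)(C)OO
Why: Katsuki–Sharpless asymmetric epoxidation of an (E)-2-methylallylic alcohol; the D-(−)-tartrate ligand delivers oxygen to the face that gives the (2R,3R)-epoxide, which fixes C11 (R) directly and C12 as the R precursor of the S centre formed by inversion in step 10.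

Step 4
Reactants: 4 [(2R,3R)-3-[(3S)-5-{[tert-butyl(diphenyl)silyl]oxy}-3-methylpentyl]-2-methyloxiran-2-yl]methanol
Product: 5 [(2R,3R)-3-[(3S)-5-{[tert-butyl(diphenyl)silyl]oxy}-3-methylpentyl]-2-methyloxiran-2-yl]methyl trifluoromethanesulfonate
Conditions: Tf2O, 2,6-lutidine, CH2Cl2, −78 °C; used crude
Reagents that add atoms: trifluoromethanesulfonic anhydride, O=S(=O)(OS(=O)(=O)C(F)(F)F)C(F)(F)F
Why: O-Sulfonylation of the primary epoxy alcohol gives a 1,2-dielectrophile whose triflate carbon C13 has no β-hydrogen (C12 is quaternary), so it can only be substituted; no configuration changes.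

Step 5
Reactants: 6 prop-2-yn-1-ol, 7 isopropylmagnesium chloride
Product: 9 3-methyl-2-methylidenebutan-1-ol, via alkenylmagnesium chelate 8 (not isolated)
Conditions: i-PrMgCl (2.5 equiv), CuI (10 mol %), Et2O, −10 °C → rt; then 1 M HCl, 0 °C
Reagents that add atoms: none
Why: Copper-catalysed carbomagnesiation of propargyl alcohol: after O-deprotonation the isopropyl group adds to the internal alkyne carbon in an anti sense to give a five-membered magnesium chelate, which fixes the 2-substituted regiochemistry before protonation.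

Step 6
Reactants: 9 3-methyl-2-methylidenebutan-1-ol
Product: 10 [(2R)-2-(propan-2-yl)oxiran-2-yl]methanol
Conditions: Ti(OiPr)4 (10 mol %), D-(−)-diisopropyl tartrate (12 mol %), t-BuOOH (2 equiv), 4 Å molecular sieves, CH2Cl2, −20 °C
Reagents that add atoms: tert-butyl hydroperoxide, CC(C)(C)OO
Why: Katsuki–Sharpless asymmetric epoxidation of a 2-substituted allylic alcohol; D-(−)-tartrate should give the (R)-epoxide and thereby sets the quaternary centre that becomes C1.

Step 7
Reactants: 10 [(2R)-2-(propan-2-yl)oxiran-2-yl]methanol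
Product: 12 (2S)-2-(propan-2-yl)but-3-ene-1,2-diol, via sulfonium betaine 11 (not isolated)
Conditions: Me3SI (4 equiv), n-BuLi (3.8 equiv), THF, −10 °C → rt; H2O
Reagents that add atoms: trimethylsulfonium iodide, C[S+](C)C.[I-]
Why: Dimethylsulfonium methylide (Corey–Chaykovsky reagent) opens the epoxide at its CH2 terminus and the γ-oxido sulfonium salt undergoes ylide-mediated elimination of Me2S (one-carbon homologation of an epoxide to an allylic alcohol), so the quaternary carbinol centre is never touched and a Payne shift of the epoxy alkoxide is degenerate.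

Step 8
Reactants: 12 (2S)-2-(propan-2-yl)but-3-ene-1,2-diol
Product: 13 (2S)-2-hydroxy-2-(propan-2-yl)but-3-en-1-yl 4-methylbenzenesulfonate
Conditions: TsCl (1.1 equiv), pyridine, CH2Cl2, 0 °C
Reagents that add atoms: 4-methylbenzenesulfonyl chloride, Cc1ccc(cc1)S(Cl)(=O)=O
Why: Selective sulfonylation: only the primary hydroxyl should react, the tertiary allylic one is too hindered.

Step 9
Reactants: 13 (2S)-2-hydroxy-2-(propan-2-yl)but-3-en-1-yl 4-methylbenzenesulfonate
Product: 15 (3S)-4-methyl-3-[(phenylsulfanyl)methyl]pent-1-en-3-ol, via vinyl epoxide 14 (not isolated)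
Conditions: PhSH (1.5 equiv), K2CO3 (2.5 equiv), DMF, rt
Reagents that add atoms: benzenethiol, Sc1ccccc1
Why: Intramolecular Williamson closure to the vinyl epoxide followed by SN2 opening by thiolate at the unhindered CH2 terminus (direct displacement of the tosylate leads to the same product) installs a reductively cleavable C–S bond at C14 without touching C1.

Step 10
Reactants: 15 (3S)-4-methyl-3-[(phenylsulfanyl)methyl]pent-1-en-3-ol, 5 [(2R,3R)-3-[(3S)-5-{[tert-butyl(diphenyl)silyl]oxy}-3-methylpentyl]-2-methyloxiran-2-yl]methyl trifluoromethanesulfonate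
Product: 19 (1R,4S)-6-{[tert-butyl(diphenyl)silyl]oxy}-1-[(2S,5S)-5-ethenyl-2-methyl-5-(propan-2-yl)oxolan-2-yl]-4-methylhexan-1-ol, via dilithio alkoxide 16 (not isolated), via phenylthio cuprate 17 (not isolated), via hydroxy epoxide 18 (not isolated)
Conditions: n-BuLi (1.0 equiv), THF, −78 °C; LiDBB (lithium 4,4'-di-tert-butylbiphenylide, 2.05 equiv), −78 °C; CuBr·SMe2 (1.0 equiv), −78 → −50 °C; 5 (0.8 equiv), −78 → −30 °C; then camphorsulfonic acid (3 equiv), CH2Cl2, −30 → 0 °C
Reagents that add atoms: none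
Why: Proposed new method: O-deprotonation and reductive cleavage of the C–S bond of 15 by the arene radical anion give the C14,O-dilithio species 16, whose by-product LiSPh is bound by CuBr as the non-transferable ligand of mixed cuprate 17; 17 displaces the primary triflate of 5 by SN2 at C13 (C13–C14 bond) and, once acid frees the tertiary C1 hydroxyl of 18, this oxygen opens the adjacent epoxide at C12 (O–C12 bond). The closest known reaction types are the reductive lithiation of β-(phenylthio) alkoxides to β-lithio alkoxides and their thiolate cuprates, the alkylation of cuprates by 2,3-epoxy triflates and the acid-catalysed cyclisation of 4,5-epoxy alcohols to 2-(1-hydroxyalkyl)oxolanes; new is their union into a formal [3+2] annulation of a 1,3-C,O-dianion with a 1,2-dielectrophile. The oxolane is closed in the 5-exo-tet mode. C12 is set by inversion at the epoxide carbon (so it is dictated by the tartrate of step 3), C11 keeps its epoxide configuration and appears as the free carbinol, and C1 is carried unchanged from 15, which places the two future macrocycle arms cis on the oxolane by building-block control alone. The step needs alkyl instead of thiolate transfer (thiolate is the dummy ligand), triflate displacement before epoxide attack (a primary triflate should far outpace a trisubstituted epoxide toward cuprates, and quaternary C12 excludes elimination), survival of the β-oxido organometallic (held at or below −50 °C, where loss of Li2O should be slow) and 5-exo instead of 6-endo opening (favoured by ring size and by the tertiary C12).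

Step 11
Reactants: 19 (1R,4S)-6-{[tert-butyl(diphenyl)silyl]oxy}-1-[(2S,5S)-5-ethenyl-2-methyl-5-(propan-2-yl)oxolan-2-yl]-4-methylhexan-1-ol
Product: 20 (1R,4S)-6-{[tert-butyl(diphenyl)silyl]oxy}-1-[(2S,5S)-5-ethenyl-2-methyl-5-(propan-2-yl)oxolan-2-yl]-4-methylhexyl acetate
Conditions: Ac2O, pyridine, DMAP (cat.), CH2Cl2, rt
Reagents that add atoms: acetic anhydride, CC(=O)OC(C)=O
Why: DMAP-catalysed acylation of the only free hydroxyl, the hindered secondary C11 carbinol, installs the acetate of the target.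

Step 12
Reactants: 20 (1R,4S)-6-{[tert-butyl(diphenyl)silyl]oxy}-1-[(2S,5S)-5-ethenyl-2-methyl-5-(propan-2-yl)oxolan-2-yl]-4-methylhexyl acetate
Product: 21 (1R,4S)-1-[(2S,5S)-5-ethenyl-2-methyl-5-(propan-2-yl)oxolan-2-yl]-6-hydroxy-4-methylhexyl acetate
Conditions: HF·pyridine, pyridine, THF, 0 °C → rt
Reagents that add atoms: none
Why: Fluoride cleavage of the primary silyl ether under buffered conditions that should leave the acetate and the tertiary allylic ether intact.

Step 13
Reactants: 21 (1R,4S)-1-[(2S,5S)-5-ethenyl-2-methyl-5-(propan-2-yl)oxolan-2-yl]-6-hydroxy-4-methylhexyl acetate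
Product: 22 (1R,4S)-1-[(2S,5S)-5-ethenyl-2-methyl-5-(propan-2-yl)oxolan-2-yl]-4-methyl-6-oxohexyl acetate
Conditions: Dess–Martin periodinane, CH2Cl2, 0 °C → rt
Reagents that add atoms: none
Why: Dess–Martin oxidation of the primary alcohol to the C6 aldehyde under neutral conditions; no stereocentre is α to the new carbonyl.

Step 14
Reactants: 23 (R)-2-methylglycidol
Product: 25 (2S)-2-methylbut-3-ene-1,2-diol, via sulfonium betaine 24 (not isolated)
Conditions: Me3SI (4 equiv), n-BuLi (3.8 equiv), THF, −10 °C → rt; H2O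
Reagents that add atoms: trimethylsulfonium iodide, C[S+](C)C.[I-]
Why: Same ylide-mediated one-carbon homologation of an epoxide to an allylic alcohol as in step 7; the quaternary centre that becomes C4 is not touched.

Step 15
Reactants: 25 (2S)-2-methylbut-3-ene-1,2-diol
Product: 26 (2S)-2-hydroxy-2-methylbut-3-en-1-yl 4-methylbenzenesulfonate
Conditions: TsCl (1.1 equiv), pyridine, CH2Cl2, 0 °C
Reagents that add atoms: 4-methylbenzenesulfonyl chloride, Cc1ccc(cc1)S(Cl)(=O)=O
Why: Selective sulfonylation of the primary hydroxyl in the presence of the tertiary allylic one.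

Step 16
Reactants: 26 (2S)-2-hydroxy-2-methylbut-3-en-1-yl 4-methylbenzenesulfonate
Product: 28 (2S)-2-methyl-1-(phenylsulfanyl)but-3-en-2-ol, via vinyl epoxide 27 (not isolated)
Conditions: PhSH (1.5 equiv), K2CO3 (2.5 equiv), DMF, rt
Reagents that add atoms: benzenethiol, Sc1ccccc1
Why: Williamson closure to the vinyl epoxide and SN2 opening by thiolate at the CH2 terminus, as in step 9; C4 is not touched.

Step 17
Reactants: 28 (2S)-2-methyl-1-(phenylsulfanyl)but-3-en-2-ol, 22 (1R,4S)-1-[(2S,5S)-5-ethenyl-2-methyl-5-(propan-2-yl)oxolan-2-yl]-4-methyl-6-oxohexyl acetate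
Product: 31 (1R,4S,8R)-1-[(2S,5S)-5-ethenyl-2-methyl-5-(propan-2-yl)oxolan-2-yl]-6,8-dihydroxy-4,8-dimethyldec-9-en-1-yl acetate (both C6 epimers), via dilithio alkoxide 29 (not isolated), via organocerium reagent 30 (not isolated)
Conditions: 28 (1.4 equiv), n-BuLi (1.4 equiv), THF, −78 °C; LiDBB (2.9 equiv), −78 °C; CeCl3 (1.8 equiv), −78 °C; then 22, −78 °C; H2O
Reagents that add atoms: none
Why: Reductive lithiation of the C–S bond of the lithium alkoxide gives a β-lithio alkoxide, which after transmetalation to the less basic organocerium should add to the aldehyde in the presence of the acetate (organocerium carbonyl addition); the new C6 carbinol centre needs no control because it is oxidised in step 18, and C4 comes unchanged from 28.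

Step 18
Reactants: 31 (1R,4S,8R)-1-[(2S,5S)-5-ethenyl-2-methyl-5-(propan-2-yl)oxolan-2-yl]-6,8-dihydroxy-4,8-dimethyldec-9-en-1-yl acetate
Product: 32 (1R,4S,8R)-1-[(2S,5S)-5-ethenyl-2-methyl-5-(propan-2-yl)oxolan-2-yl]-8-hydroxy-4,8-dimethyl-6-oxodec-9-en-1-yl acetate
Conditions: Dess–Martin periodinane, pyridine, CH2Cl2, 0 °C
Reagents that add atoms: none
Why: Dess–Martin oxidation converts the secondary C6 carbinol into the ketone while the tertiary allylic C4 hydroxyl cannot be oxidised, giving the β-hydroxy ketone.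

Step 19
Reactants: 32 (1R,4S,8R)-1-[(2S,5S)-5-ethenyl-2-methyl-5-(propan-2-yl)oxolan-2-yl]-8-hydroxy-4,8-dimethyl-6-oxodec-9-en-1-yl acetate
Product: 33 (1S,2R,5S,9R,10E,12S)-9-hydroxy-1,5,9-trimethyl-7-oxo-12-(propan-2-yl)-15-oxabicyclo[10.2.1]pentadec-10-en-2-yl acetate (CNP0131678.1)
Conditions: second-generation Hoveyda–Grubbs catalyst RuCl2(H2IMes)(=CH–C6H4-2-OiPr) (10 mol %), toluene (1 mM), 80 °C, argon sparge
Reagents that add atoms: none
Why: Ring-closing metathesis: the ruthenium carbene should initiate at the vinyl group of the free tertiary allylic alcohol and close the 14-membered ring onto the oxolane vinyl group with loss of ethene; the two fully substituted allylic carbons are expected to enforce the (E)-alkene, and no allylic hydrogen is available for isomerisation.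

## Compound list

1 | (S)-citronellol, (3S)-3,7-dimethyloct-6-en-1-ol | CC(C)=CCC[C@H](C)CCO | starting material
2 | tert-butyl{[(3S)-3,7-dimethyloct-6-en-1-yl]oxy}diphenylsilane | CC(C)=CCC[C@H](C)CCO[Si](c1ccccc1)(c2ccccc2)C(C)(C)C | intermediate
3 | (2E,6S)-8-{[tert-butyl(diphenyl)silyl]oxy}-2,6-dimethyloct-2-en-1-ol | OC/C(C)=C/CC[C@H](C)CCO[Si](c1ccccc1)(c2ccccc2)C(C)(C)C | intermediate
4 | [(2R,3R)-3-[(3S)-5-{[tert-butyl(diphenyl)silyl]oxy}-3-methylpentyl]-2-methyloxiran-2-yl]methanol | OC[C@@]1(C)O[C@@H]1CC[C@H](C)CCO[Si](c2ccccc2)(c3ccccc3)C(C)(C)C | intermediate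
5 | [(2R,3R)-3-[(3S)-5-{[tert-butyl(diphenyl)silyl]oxy}-3-methylpentyl]-2-methyloxiran-2-yl]methyl trifluoromethanesulfonate | O=S(=O)(OC[C@@]1(C)O[C@@H]1CC[C@H](C)CCO[Si](c2ccccc2)(c3ccccc3)C(C)(C)C)C(F)(F)F | intermediate
6 | prop-2-yn-1-ol | C#CCO | starting material
7 | isopropylmagnesium chloride | CC(C)[Mg]Cl | starting material
8 | chloromagnesium (Z)-3-(chloromagnesio)-2-(propan-2-yl)prop-2-en-1-olate | Cl[Mg]/C=C(\CO[Mg]Cl)C(C)C | intermediate
9 | 3-methyl-2-methylidenebutan-1-ol | C=C(CO)C(C)C | intermediate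
10 | [(2R)-2-(propan-2-yl)oxiran-2-yl]methanol | OC[C@]1(C(C)C)CO1 | intermediate
11 | lithium (2R)-4-(dimethylsulfonio)-2-oxido-2-(propan-2-yl)butan-1-olate (sulfonium betaine) | C[S+](C)CC[C@@]([O-])(C(C)C)CO[Li] | intermediate
12 | (2S)-2-(propan-2-yl)but-3-ene-1,2-diol | C=C[C@@](O)(C(C)C)CO | intermediate
13 | (2S)-2-hydroxy-2-(propan-2-yl)but-3-en-1-yl 4-methylbenzenesulfonate | C=C[C@@](O)(C(C)C)COS(=O)(=O)c1ccc(C)cc1 | intermediate
14 | (2S)-2-ethenyl-2-(propan-2-yl)oxirane | C=C[C@@]1(C(C)C)CO1 | intermediate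
15 | (3S)-4-methyl-3-[(phenylsulfanyl)methyl]pent-1-en-3-ol | C=C[C@@](O)(C(C)C)CSc1ccccc1 | intermediate
16 | lithium (3S)-3-(lithiomethyl)-4-methylpent-1-en-3-olate | C=C[C@@](O[Li])(C(C)C)C[Li] | intermediate
17 | lithium {[(2S)-2-(lithiooxy)-2-(propan-2-yl)but-3-en-1-yl]}(phenylthio)cuprate | C=C[C@@](O[Li])(C(C)C)C[Cu-]Sc1ccccc1.[Li+] | intermediate
18 | (3S)-3-{2-[(2R,3R)-3-[(3S)-5-{[tert-butyl(diphenyl)silyl]oxy}-3-methylpentyl]-2-methyloxiran-2-yl]ethyl}-4-methylpent-1-en-3-ol | C=C[C@@](O)(C(C)C)CC[C@@]1(C)O[C@@H]1CC[C@H](C)CCO[Si](c2ccccc2)(c3ccccc3)C(C)(C)C | intermediate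
19 | (1R,4S)-6-{[tert-butyl(diphenyl)silyl]oxy}-1-[(2S,5S)-5-ethenyl-2-methyl-5-(propan-2-yl)oxolan-2-yl]-4-methylhexan-1-ol | C=C[C@@]1(C(C)C)CC[C@](C)(O1)[C@H](O)CC[C@H](C)CCO[Si](c2ccccc2)(c3ccccc3)C(C)(C)C | intermediate
20 | (1R,4S)-6-{[tert-butyl(diphenyl)silyl]oxy}-1-[(2S,5S)-5-ethenyl-2-methyl-5-(propan-2-yl)oxolan-2-yl]-4-methylhexyl acetate | C=C[C@@]1(C(C)C)CC[C@](C)(O1)[C@H](OC(C)=O)CC[C@H](C)CCO[Si](c2ccccc2)(c3ccccc3)C(C)(C)C | intermediate
21 | (1R,4S)-1-[(2S,5S)-5-ethenyl-2-methyl-5-(propan-2-yl)oxolan-2-yl]-6-hydroxy-4-methylhexyl acetate | C=C[C@@]1(C(C)C)CC[C@](C)(O1)[C@H](OC(C)=O)CC[C@H](C)CCO | intermediate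
22 | (1R,4S)-1-[(2S,5S)-5-ethenyl-2-methyl-5-(propan-2-yl)oxolan-2-yl]-4-methyl-6-oxohexyl acetate | C=C[C@@]1(C(C)C)CC[C@](C)(O1)[C@H](OC(C)=O)CC[C@H](C)CC=O | intermediate
23 | (R)-2-methylglycidol, [(2R)-2-methyloxiran-2-yl]methanol | OC[C@]1(C)CO1 | starting material
24 | lithium (2S)-4-(dimethylsulfonio)-2-methyl-2-oxidobutan-1-olate (sulfonium betaine) | C[S+](C)CC[C@@]([O-])(C)CO[Li] | intermediate
25 | (2S)-2-methylbut-3-ene-1,2-diol | C=C[C@@](O)(C)CO | intermediate
26 | (2S)-2-hydroxy-2-methylbut-3-en-1-yl 4-methylbenzenesulfonate | C=C[C@@](O)(C)COS(=O)(=O)c1ccc(C)cc1 | intermediate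
27 | (2S)-2-ethenyl-2-methyloxirane | C=C[C@@]1(C)CO1 | intermediate
28 | (2S)-2-methyl-1-(phenylsulfanyl)but-3-en-2-ol | C=C[C@@](O)(C)CSc1ccccc1 | intermediate
29 | lithium (2R)-1-lithio-2-methylbut-3-en-2-olate | C=C[C@@](O[Li])(C)C[Li] | intermediate
30 | dichloro[(2S)-2-(lithiooxy)-2-methylbut-3-en-1-yl]cerium | C=C[C@@](O[Li])(C)C[Ce](Cl)Cl | intermediate
31 | (1R,4S,8R)-1-[(2S,5S)-5-ethenyl-2-methyl-5-(propan-2-yl)oxolan-2-yl]-6,8-dihydroxy-4,8-dimethyldec-9-en-1-yl acetate (C6 epimers) | C=C[C@@]1(C(C)C)CC[C@](C)(O1)[C@H](OC(C)=O)CC[C@H](C)CC(O)C[C@@](C)(O)C=C | intermediate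
32 | (1R,4S,8R)-1-[(2S,5S)-5-ethenyl-2-methyl-5-(propan-2-yl)oxolan-2-yl]-8-hydroxy-4,8-dimethyl-6-oxodec-9-en-1-yl acetate | C=C[C@@]1(C(C)C)CC[C@](C)(O1)[C@H](OC(C)=O)CC[C@H](C)CC(=O)C[C@@](C)(O)C=C | intermediate
33 | (1S,2R,5S,9R,10E,12S)-9-hydroxy-1,5,9-trimethyl-7-oxo-12-(propan-2-yl)-15-oxabicyclo[10.2.1]pentadec-10-en-2-yl acetate (CNP0131678.1) | CC(=O)O[C@@H]1CC[C@H](C)CC(=O)C[C@@](C)(O)/C=C/[C@@]2(C(C)C)CC[C@]1(C)O2 | target

## Step count and risks

Total step count: 19. Longest linear sequence: 12 steps (steps 5–13 and 17–19, from prop-2-yn-1-ol).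

Steps most likely to fail:

1. Step 10 (proposed method). What may go wrong: loss of Li2O from the β-oxido organometallic before C–C coupling, transfer of the thiolate instead of the alkyl group, or acid-promoted ionisation of the tertiary allylic alcohol in competition with epoxide opening. The fallback uses known reactions only, sets out from triflate 5 and returns at 19. Triflate 5 is alkylated at C13 by the kinetic lithium enolate of 3-methylbutan-2-one (LDA, THF, −78 °C) to give 1-[(2R,3R)-3-[(3S)-5-{[tert-butyl(diphenyl)silyl]oxy}-3-methylpentyl]-2-methyloxiran-2-yl]-4-methylpentan-3-one F1. Vinylmagnesium bromide with CeCl3 (THF, −78 °C) then adds to the ketone without facial control and should give hydroxy epoxide 18 together with its C1 epimer F2. Camphorsulfonic acid (CH2Cl2, 0 °C) closes both by the same 5-exo opening to 19 and the C1-epimeric oxolane F3, which are separated by chromatography. The price is the loss of reagent control at C1.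

2. Step 19. What may go wrong: slow productive metathesis between two vinyl groups that both sit on fully substituted carbons, so that catalyst decay or intermolecular dimerisation through the carbinol terminus outruns ring closure; incomplete E selectivity. The fallback sets out from aldehyde 22 and returns at 33; it closes the ring by olefination and creates C4 afterwards. The dianion of dimethyl (2-oxopropyl)phosphonate (NaH, then n-BuLi, THF, −78 °C) adds through its terminal carbon to 22 to give δ-hydroxy β-keto phosphonate F4, which is silylated (Et3SiCl, imidazole) to triethylsilyl ether F5. Ozonolysis of the vinyl group (O3, CH2Cl2, −78 °C; PPh3) gives oxolane aldehyde F6. Intramolecular Horner–Wadsworth–Emmons reaction (LiCl, i-Pr2NEt, MeCN, high dilution) should give the macrocyclic (E)-enone F7. MeCeCl2 (from MeLi and CeCl3, THF, −78 °C) adds 1,2 to the enone carbonyl to give tertiary allylic alcohol F8; the face of attack is dictated by the macrocycle and would have to be checked. HF·pyridine gives diol F9, and Dess–Martin oxidation of its secondary hydroxyl gives 33.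

3. Step 17. What may go wrong: reduction of the aldehyde or acetate by residual radical anion, attack on the acetate or enolisation by the organometallic, or elimination of Li2O from the β-lithio alkoxide before transmetalation. The fallback sets out from 22 and returns at 32; it makes the C4–C5 bond by an aldol addition instead. MeMgBr (THF, −78 °C) converts 22 into secondary alcohol F10, and Dess–Martin oxidation gives methyl ketone F11. Its kinetic lithium enolate (LDA, THF, −78 °C, deprotonation at the methyl group) adds 1,2 to methyl vinyl ketone at −78 °C to give 32 together with its C4 epimer F12, separated by chromatography. C4 is then not reagent-controlled.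

## Further compounds

F1 | step 10 | 1-[(2R,3R)-3-[(3S)-5-{[tert-butyl(diphenyl)silyl]oxy}-3-methylpentyl]-2-methyloxiran-2-yl]-4-methylpentan-3-one | CC(C)C(=O)CC[C@@]1(C)O[C@@H]1CC[C@H](C)CCO[Si](c2ccccc2)(c3ccccc3)C(C)(C)C
F2 | step 10 | (3R)-3-{2-[(2R,3R)-3-[(3S)-5-{[tert-butyl(diphenyl)silyl]oxy}-3-methylpentyl]-2-methyloxiran-2-yl]ethyl}-4-methylpent-1-en-3-ol (C1 epimer of 18) | C=C[C@](O)(C(C)C)CC[C@@]1(C)O[C@@H]1CC[C@H](C)CCO[Si](c2ccccc2)(c3ccccc3)C(C)(C)C
F3 | step 10 | (1R,4S)-6-{[tert-butyl(diphenyl)silyl]oxy}-1-[(2S,5R)-5-ethenyl-2-methyl-5-(propan-2-yl)oxolan-2-yl]-4-methylhexan-1-ol (C1 epimer of 19) | C=C[C@]1(C(C)C)CC[C@](C)(O1)[C@H](O)CC[C@H](C)CCO[Si](c2ccccc2)(c3ccccc3)C(C)(C)C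
F4 | step 19 | dimethyl [(6S,9R)-9-acetoxy-9-[(2S,5S)-5-ethenyl-2-methyl-5-(propan-2-yl)oxolan-2-yl]-4-hydroxy-6-methyl-2-oxononyl]phosphonate (C4 epimers of the chain) | C=C[C@@]1(C(C)C)CC[C@](C)(O1)[C@H](OC(C)=O)CC[C@H](C)CC(O)CC(=O)CP(=O)(OC)OC
F5 | step 19 | dimethyl [(6S,9R)-9-acetoxy-9-[(2S,5S)-5-ethenyl-2-methyl-5-(propan-2-yl)oxolan-2-yl]-6-methyl-2-oxo-4-[(triethylsilyl)oxy]nonyl]phosphonate | C=C[C@@]1(C(C)C)CC[C@](C)(O1)[C@H](OC(C)=O)CC[C@H](C)CC(O[Si](CC)(CC)CC)CC(=O)CP(=O)(OC)OC
F6 | step 19 | dimethyl [(6S,9R)-9-acetoxy-9-[(2S,5S)-5-formyl-2-methyl-5-(propan-2-yl)oxolan-2-yl]-6-methyl-2-oxo-4-[(triethylsilyl)oxy]nonyl]phosphonate | O=C[C@@]1(C(C)C)CC[C@](C)(O1)[C@H](OC(C)=O)CC[C@H](C)CC(O[Si](CC)(CC)CC)CC(=O)CP(=O)(OC)OC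
F7 | step 19 | (1S,2R,5S,10E,12S)-1,5-dimethyl-9-oxo-12-(propan-2-yl)-7-[(triethylsilyl)oxy]-15-oxabicyclo[10.2.1]pentadec-10-en-2-yl acetate | CC(=O)O[C@@H]1CC[C@H](C)CC(O[Si](CC)(CC)CC)CC(=O)/C=C/[C@@]2(C(C)C)CC[C@]1(C)O2
F8 | step 19 | (1S,2R,5S,9R,10E,12S)-9-hydroxy-1,5,9-trimethyl-12-(propan-2-yl)-7-[(triethylsilyl)oxy]-15-oxabicyclo[10.2.1]pentadec-10-en-2-yl acetate | CC(=O)O[C@@H]1CC[C@H](C)CC(O[Si](CC)(CC)CC)C[C@@](C)(O)/C=C/[C@@]2(C(C)C)CC[C@]1(C)O2
F9 | step 19 | (1S,2R,5S,9R,10E,12S)-7,9-dihydroxy-1,5,9-trimethyl-12-(propan-2-yl)-15-oxabicyclo[10.2.1]pentadec-10-en-2-yl acetate | CC(=O)O[C@@H]1CC[C@H](C)CC(O)C[C@@](C)(O)/C=C/[C@@]2(C(C)C)CC[C@]1(C)O2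
F10 | step 17 | (1R,4S)-1-[(2S,5S)-5-ethenyl-2-methyl-5-(propan-2-yl)oxolan-2-yl]-6-hydroxy-4-methylheptyl acetate (C6 epimers) | C=C[C@@]1(C(C)C)CC[C@](C)(O1)[C@H](OC(C)=O)CC[C@H](C)CC(C)O
F11 | step 17 | (1R,4S)-1-[(2S,5S)-5-ethenyl-2-methyl-5-(propan-2-yl)oxolan-2-yl]-4-methyl-6-oxoheptyl acetate | C=C[C@@]1(C(C)C)CC[C@](C)(O1)[C@H](OC(C)=O)CC[C@H](C)CC(C)=O
F12 | step 17 | (1R,4S,8S)-1-[(2S,5S)-5-ethenyl-2-methyl-5-(propan-2-yl)oxolan-2-yl]-8-hydroxy-4,8-dimethyl-6-oxodec-9-en-1-yl acetate (C4 epimer of 32) | C=C[C@@]1(C(C)C)CC[C@](C)(O1)[C@H](OC(C)=O)CC[C@H](C)CC(=O)C[C@](C)(O)C=C
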